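**Retrosynthetic overview**

1. The target, 1-(3,5-dihydroxyphenyl)heptadecan-2-one, is traced back to its ethylene ketal, so the chain ketone is unmasked only in the last step.
2. The strategy rests on the benzene ring: C1 carries the 2-oxoheptadecyl chain and C3 and C5 carry the hydroxyls. C1, C3, C5 and the chain ketone carbon are therefore every second carbon of one unbranched chain, a palmitoyl-primed poly-β-ketone folded by a single bond between C1 and C2.
3. Key disconnection: ring bond C1–C2 (intramolecular aldol) leads to a 1-substituted heptane-2,4,6-trione, which is the hydrate of 2-methyl-6-[(2-pentadecyl-1,3-dioxolan-2-yl)methyl]-4H-pyran-4-one.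
4. That pyranone comes from ketalisation of 2-methyl-6-(2-oxoheptadecyl)-4H-pyran-4-one, which comes from lateral acylation of 2,6-dimethyl-4H-pyran-4-one with methyl hexadecanoate.
5. Ring order: the pyranone ring is bought, the dioxolane is added in step 2, the benzene ring is made from the pyranone ring in step 3, and the dioxolane is removed in step 4.

Key step: step 3

Remark: the target has no stereocentre and no configured double bond, so no step has to control configuration. Intermediates 8 and 9 exist as barium enolates in the flask and are drawn in their neutral carbonyl forms.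

**Route**

Step 1
Reactants: 1 2,6-dimethyl-4H-pyran-4-one; 2 methyl hexadecanoate
Product: 5 2-methyl-6-(2-oxoheptadecyl)-4H-pyran-4-one, via lithiated pyranone 3 (not isolated), via acylated lithium enolate 4 (not isolated)
Conditions: 1 (2.2 equiv), LiN(SiMe3)2 (2.2 equiv), THF, −78 °C, 30 min; then 2 (1.0 equiv), −78 → −20 °C; 1 M HCl, 0 °C
Reagents that add atoms: none
Why: Lateral (vinylogous) deprotonation of one ring methyl group gives dienolate 3, which reacts at its exocyclic carbon with the ester in a Claisen-type acylation; a second equivalent of 3 deprotonates the more acidic β-keto product to enolate 4 (returning 1), which shields it from further addition until the acid quench, and no stereocentre is formed.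

Step 2
Reactants: 5 2-methyl-6-(2-oxoheptadecyl)-4H-pyran-4-one; 6 ethylene glycol (ethane-1,2-diol)
Product: 7 2-methyl-6-[(2-pentadecyl-1,3-dioxolan-2-yl)methyl]-4H-pyran-4-one
Conditions: 6 (5 equiv), 4-MeC6H4SO3H·H2O (0.1 equiv), toluene, reflux, Dean–Stark
Reagents that add atoms: none
Why: Acid-catalysed ketalisation with azeotropic removal of water should convert the side-chain ketone, the only true ketone in 5, into its dioxolane, because the ring C4 carbonyl is a doubly vinylogous ester that is only protonated reversibly to a hydroxypyrylium ion (still acidic enough to carry the catalysis) and does not ketalise; no stereocentre is formed.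

Step 3
Reactants: 7 2-methyl-6-[(2-pentadecyl-1,3-dioxolan-2-yl)methyl]-4H-pyran-4-one
Product: 10 5-[(2-pentadecyl-1,3-dioxolan-2-yl)methyl]benzene-1,3-diol, via open-chain triketone 8 (not isolated), via cyclic aldol adduct 9 (not isolated)
Conditions: Ba(OH)2·8H2O (4 equiv), H2O/1,4-dioxane 1:1 (degassed), Ar, 25 °C then 85 °C; then CO2 to pH 8, filter
Reagents that add atoms: water, O (its oxygen enters on ring opening; one molecule of water is lost again on aromatisation)
Why: Hydroxide adds in 1,4-fashion to a ring carbon next to the pyranone oxygen (C6 or C2) and the hemiketal collapses with cleavage of the ring C–O bond, which unmasks triketone 8 as its barium enolate. The closest known reaction type is the alkaline opening of 2,6-dimethyl-4-pyranone to heptane-2,4,6-trione followed by aldol aromatisation of that triketone to orcinol. The benzene ring is closed by a 6-(enolendo)-exo-trig intramolecular aldol addition in which the methyl carbon C7 of 8, as its terminal enolate, attacks the C2 ketone that carries the dioxolanylmethyl group and gives carbinol 9; these two atoms become arene carbons C2 and C1. E1cB loss of the tertiary hydroxyl from 9 and enolisation of the two remaining carbonyl groups then give the resorcinol irreversibly, which should draw the reversible aldol equilibria through. No stereocentre is created. The step needs closure from C7 onto C2 in preference to closure from the C1 methylene onto the C6 acetyl carbonyl and to retro-Claisen scission; C1 is a neopentyl-type carbon beside the fully substituted ketal carbon and so a poor nucleophile, the base-stable dioxolane keeps the fourth carbonyl out of the enolate chemistry, and the central carbons C3 and C5 could only close strained four-membered rings.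

Step 4
Reactants: 10 5-[(2-pentadecyl-1,3-dioxolan-2-yl)methyl]benzene-1,3-diol
Product: 11 1-(3,5-dihydroxyphenyl)heptadecan-2-one
Conditions: 2 M HCl/THF 1:4 (degassed), Ar, 25 °C
Reagents that add atoms: water, O
Why: Acid-catalysed hydrolysis of the dialkyl ketal through its oxocarbenium ion should free the chain ketone under conditions that leave the resorcinol and the benzylic methylene untouched, and no stereocentre is involved.

**Compound list**

1 | 2,6-dimethyl-4H-pyran-4-one | Cc1cc(=O)cc(C)o1 | starting material
2 | methyl hexadecanoate | CCCCCCCCCCCCCCCC(=O)OC | starting material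
3 | lithium 6-methyl-2-methylidene-2H-pyran-4-olate (laterally lithiated 1) | C=C1C=C(O[Li])C=C(C)O1 | intermediate
4 | lithium 1-(6-methyl-4-oxo-4H-pyran-2-yl)heptadec-1-en-2-olate (lithium enolate of 5; enolate geometry not defined and lost on protonation) | CCCCCCCCCCCCCCCC(O[Li])=Cc1cc(=O)cc(C)o1 | intermediate
5 | 2-methyl-6-(2-oxoheptadecyl)-4H-pyran-4-one | CCCCCCCCCCCCCCCC(=O)Cc1cc(=O)cc(C)o1 | intermediate
6 | ethylene glycol (ethane-1,2-diol) | OCCO | starting material
7 | 2-methyl-6-[(2-pentadecyl-1,3-dioxolan-2-yl)methyl]-4H-pyran-4-one | CCCCCCCCCCCCCCCC1(Cc2cc(=O)cc(C)o2)OCCO1 | intermediate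
8 | 1-(2-pentadecyl-1,3-dioxolan-2-yl)heptane-2,4,6-trione | CCCCCCCCCCCCCCCC1(CC(=O)CC(=O)CC(C)=O)OCCO1 | intermediate
9 | 5-hydroxy-5-[(2-pentadecyl-1,3-dioxolan-2-yl)methyl]cyclohexane-1,3-dione | CCCCCCCCCCCCCCCC1(CC2(O)CC(=O)CC(=O)C2)OCCO1 | intermediate
10 | 5-[(2-pentadecyl-1,3-dioxolan-2-yl)methyl]benzene-1,3-diol | CCCCCCCCCCCCCCCC1(Cc2cc(O)cc(O)c2)OCCO1 | intermediate
11 | 1-(3,5-dihydroxyphenyl)heptadecan-2-one | CCCCCCCCCCCCCCCC(=O)Cc1cc(O)cc(O)c1 | target

**Totals**

Total step count: 4. Longest linear sequence: 4 steps (1 → 5 → 7 → 10 → 11).

**Steps most likely to fail**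

Step 3 (key step). Three processes could divert the triketone before it aromatises:
- hydroxide could cleave it by retro-Claisen scission;
- the enolate next to the dioxolane could expel a ring oxygen (E1cB opening to a hydroxyethyl enol ether), bringing the chain carbonyl back into the polyketone;
- the aldol could close in the reverse direction, from the chain methylene onto the acetyl carbonyl.

Poor solubility of the C15 chain in the aqueous base could also slow ring opening. The fallback gives up ring construction and uses a preformed arene; it sets out from methyl hexadecanoate 2 and comes back at target 11. Ester 2 would be converted with MeNH(OMe)·HCl and i-PrMgCl (THF, −20 °C) into N-methoxy-N-methylhexadecanamide F1. (3,5-Dimethoxybenzyl)magnesium chloride F2, prepared from commercial 3,5-dimethoxybenzyl chloride and Mg turnings (THF, 0 °C, high dilution to limit Wurtz coupling), should add once to F1 and give 1-(3,5-dimethoxyphenyl)heptadecan-2-one F3 after work-up with 1 M HCl. BBr3 (CH2Cl2, −78 → 0 °C) would then cleave both methyl ethers to give 11.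

Step 1. Proton transfer from the ester α-methylene or from the product could quench the dienolate, and on warming the dienolate could add to a second pyranone molecule, so conversion of the ester may be low. The fallback replaces acylation by aldol addition and oxidation; it sets out from pyranone 1 (through its lithiated form 3) and comes back at keto pyranone 5. Dienolate 3 would be treated with commercial hexadecanal (THF, −78 °C, NH4Cl quench) to give racemic 2-(2-hydroxyheptadecyl)-6-methyl-4H-pyran-4-one F4. Dess–Martin periodinane (1.1 equiv, NaHCO3, CH2Cl2, 0 → 25 °C) would oxidise the secondary alcohol to 5.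

Step 2. The side-chain ketone is partly enolised into conjugation with the ring and may ketalise incompletely, and hot acid with traces of water could open and re-close the pyranone with scrambling of its substituents. The fallback builds the protected triketone without passing through a pyranone; it sets out from methyl hexadecanoate 2 and ethylene glycol 6 and comes back at triketone 8.
- Crossed Claisen condensation of 2 with lithium 1-methoxyethen-1-olate F5 (from methyl acetate and LiN(i-Pr)2, THF, −78 °C, 2.2 equiv; 1 M HCl quench) should give methyl 3-oxooctadecanoate F6.
- Ketalisation of this ordinary β-keto ester with 6 (4-MeC6H4SO3H·H2O, toluene, Dean–Stark) should give methyl (2-pentadecyl-1,3-dioxolan-2-yl)acetate F7.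
- Dilithium penta-1,3-diene-2,4-diolate F8 (from pentane-2,4-dione and 2 equiv LiN(i-Pr)2, THF, 0 °C; 2.5 equiv) would be acylated at its terminal carbon by F7 and give 8 after an NH4Cl quench.
- Triketone 8 is then submitted to the Ba(OH)2 conditions of step 3; any portion that cyclodehydrates to pyranone 7 on handling is also a route compound and enters the same step.

**Further compounds**

F1 | step 3 | N-methoxy-N-methylhexadecanamide | CCCCCCCCCCCCCCCC(=O)N(C)OC
F2 | step 3 | (3,5-dimethoxybenzyl)magnesium chloride | COc1cc(C[Mg]Cl)cc(OC)c1
F3 | step 3 | 1-(3,5-dimethoxyphenyl)heptadecan-2-one | CCCCCCCCCCCCCCCC(=O)Cc1cc(OC)cc(OC)c1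
F4 | step 1 | 2-(2-hydroxyheptadecyl)-6-methyl-4H-pyran-4-one (racemic) | CCCCCCCCCCCCCCCC(O)Cc1cc(=O)cc(C)o1
F5 | step 2 | lithium 1-methoxyethen-1-olate | C=C(O[Li])OC
F6 | step 2 | methyl 3-oxooctadecanoate | CCCCCCCCCCCCCCCC(=O)CC(=O)OC
F7 | step 2 | methyl (2-pentadecyl-1,3-dioxolan-2-yl)acetate | CCCCCCCCCCCCCCCC1(CC(=O)OC)OCCO1
F8 | step 2 | dilithium penta-1,3-diene-2,4-diolate | C=C(O[Li])C=C(C)O[Li]
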